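## Structural features

Astepyrazinoxide is made of two heteroaromatic units joined through one methylene carbon: a 1H-indole attached through C3 and a fully substituted 1-hydroxypyrazin-2(1H)-one attached through C6. The pyrazinone carries the cyclic hydroxamic acid (N1–OH, C2=O), a methyl group at C3 and a lactim methyl ether at C5. The indole carries a 3-methylbut-2-enyl (prenyl) chain at C7, next to the ring-fusion carbon C7a that bears N1. The molecule has no stereocentre, and its only alkene ends in two identical methyl groups, so no configuration has to be set or protected anywhere. The fragile parts are the reducible N–O bond, the acidic and metal-binding hydroxamic acid, the electron-rich indole C2=C3 bond, and the prenyl group. The prenyl CH2 is both benzylic and allylic: acid can cyclize or hydrate the alkene, and strong base can move it into conjugation. The real difficulty is regiochemical: a lone carbon substituent at indole C7 with C4, C5 and C6 unsubstituted, and a pyrazinone with four different substituents and oxygen on the nitrogen that lies between the carbonyl carbon and the carbon bearing the indolylmethyl group. The key step uses the substitution pattern of the indole benzene ring (C3a, C4, C5, C6, C7, C7a). C7a and C7 map onto an ynamide alkyne whose outer carbon carries the prenyl CH2, C3a and C4 onto a terminal alkyne tethered to nitrogen through C2 and C3, and C5 and C6 onto acetylene.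

## Logic of the disconnections

**24 ⇒ 23 ⇒ 22.** The last two forward operations are functional-group changes. The N1–CH2 bond of the indole protecting group is cut last, and before it the O–CH3 bond of the methoxy group on the carbon attached to the oxidized nitrogen. Going backwards, the hydroxamic acid is masked as a methoxy-substituted N-oxide and the indole NH as an N-alkoxymethyl derivative. The gain is that the acidic, chelating N–OH/C=O pair and the free NH are absent during the palladium step, and that the N-oxide doubles as the activating group for the fragment union. The demand is a demethylation that distinguishes two methoxy groups and a deprotection that spares the N–O bond and the prenyl alkene.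

**22 ⇒ 17 + 21.** The bond between indole C3 and the methylene carbon is cut. The methylene carbon is then a methyl group of 21 that the adjacent N-oxide makes acidic, and C3 becomes a C–Br carbon in 17. This cut lies between the two heteroaromatic halves and is the most convergent one available. The forward step must select the methyl group beside the N-oxide over the other methyl group, stop after one arylation, and tolerate the prenyl group under hot alkoxide.

**21 ⇒ 20 ⇒ 19 ⇒ 18.** The N–O bond is removed first, which leads to centrosymmetric 20, so the forward oxidation can give only one mono-N-oxide. Removing the aromatic unsaturation gives 19, and cutting both O–CH3 bonds gives 18, a commercial cyclic dipeptide that already holds all six ring atoms and both methyl groups. The forward demands are O- rather than N-alkylation of the lactams and an oxidation that stops at the mono-N-oxide.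

**17 ⇒ 15.** The C3–Br bond and the N1–CH2 bond are cut, leaving the free indole 15. The forward bromination must choose indole C3 over the trisubstituted alkene, which is why the nitrogen is alkylated (not acylated) before bromination.

**15 ⇒ 14 ⇒ 13.** Two hydrogens are returned to C2 and C3, and the N–S bond is re-formed. The reason is that the ring-forming step needs sp3 carbons in the tether and an electron-poor nitrogen. The forward demands are a reductive N–S cleavage that leaves the alkene alone and a dehydrogenation that leaves the doubly activated CH2 alone.

**13 ⇒ 11 + 12.** Three bonds of the benzene ring are cut: C3a–C7a, C4–C5 and C6–C7. This opens both the benzene ring and the five-membered nitrogen ring and reduces a bicyclic arene to an acyclic diyne and a two-carbon gas. The position of the prenyl group is written into 11, so no aromatic substitution selectivity is ever required. The forward step needs chemoselectivity for cross-reaction of 11 with 12 over self-reaction of 11.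

**11 ⇒ 10 ⇒ 9 + 5.** The terminal alkyne C–H is traced back to a C–Si bond, and then the N–C(sp) bond of the ynamide is cut to give a secondary sulfonamide and a 1-bromoalkyne. The silyl cap is the design improvement to the precursor synthesis: a free terminal alkyne would couple with 5 under copper catalysis, so the tether alkyne must carry a base-stable bulky silyl group during N-alkynylation. The forward demands are a coupling that does not isomerize the skipped enyne and a desilylation that does not turn the ynamide into an allenamide.

**9 ⇒ 7 + 6 (through 8), and 5 ⇒ 4 ⇒ 1 (through 3) + 2.** In 9 the bond between the tether CH2 and the alkyne carbon is cut, giving a strained N-sulfonyl heterocycle and a silylacetylide. This delivers the sulfonamide N–H, the two-carbon tether and the capped alkyne in one operation. In 5 the C–Br bond is traced back to a C–Si bond, and the bond between the alkyne carbon and the prenyl CH2 is cut to give a silylacetylene and an allylic bromide. The forward demands are attack at the primary carbon of 2 (not at its tertiary end) and bromination at the alkyne without touching the alkene.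

## Other disconnections considered

**Alternative 1:** The cut is made in the pyrazinone at C5–C6 and N1–C2. The forward key step is a ZnCl2-promoted Ugi-type three-component condensation of the O-allyl oxime ether A2 of (7-prenylindol-3-yl)acetaldehyde, pyruvic acid A3 and the convertible isocyanide 2-bromo-6-isocyanopyridine A4. It gives racemic A1, in which isocyanide addition has formed C5–C6 and Mumm acyl transfer has formed N1–C2.
- In its favour: the N–O bond is present from the start as an O-allyl hydroxylamine, so no N-oxidation and no choice between two methoxy groups is needed. The whole pyrazinone backbone is assembled in one step, and the activated pyridyl amide of A1 allows ring closure with a nitrogen source between C3 and C5.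
- Against it here: it leaves the C7 prenyl problem unsolved. A2 presupposes a 7-prenylindole, which must then be homologated at C3 by two carbons to a sensitive arylacetaldehyde oxime. Oxime ethers are weak electrophiles in isocyanide chemistry, and the ketone of A3 can compete as the carbonyl component. After ring closure an O-selective methylation of an ambident hydroxypyrazinone and a deallylation in the presence of the prenyl alkene are still required.
- Comparison: in oxidation-state economy on the heterocycle this alternative is the better plan. On the benzene ring the chosen plan is better, because it fixes C7 by construction. In step count the alternative is not shorter once the synthesis of the 7-prenylindole is added, so the two are at best equal.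

**Alternative 2:** The cut is made in the pyrrole ring at N1–C2 and C3–C3a. The forward key step is a Larock heteroannulation under Pd[P(t-Bu)3]2 catalysis between 2-bromo-6-prenylaniline A6 and the silyl alkyne A7 (the 3-trimethylsilylprop-2-ynyl analogue of 21). It gives A5, with the silyl group at C2 and the complete pyrazine N-oxide already on C3.
- In its favour: it is the most convergent plan. It needs no indole N-protection, no C3 bromination and no indoline redox steps, and the bulky silyl group steers the regiochemistry of alkyne insertion reliably.
- Against it here: A6 moves the regiochemical problem to an ortho-prenylated 2-bromoaniline, where prenyl–metal couplings tend to give linear and branched products. A7 has a CH2 flanked by an alkyne and an N-oxide-activated azine, which may isomerize to an allene under the hot basic annulation conditions. The N-oxide may be deoxygenated by phosphine and zerovalent palladium. A C2 desilylation and the same selective demethylation still follow.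
- Comparison: in step economy and convergence this alternative is better than the chosen plan. In mechanistic risk the chosen plan is better, because its ring-forming step involves no acidic CH2 and no N-oxide. On positional control the two are equal only if A6 is available as a single isomer.

**Alternative 3:** The cut is made in the benzene ring at C5–C6. The forward key step is a thermal disrotatory 6π electrocyclization of the 2,3-dialkenylpyrrole A9, which has a 2-methoxyvinyl group on C3 and a prenyl-bearing 1,1-disubstituted alkene on C2. Loss of methanol from C5 and C6 then gives A8.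
- In its favour: it needs no metal and no gas. The prenyl group is placed at C7 by construction, as in the chosen plan. A8 is identical with 16 of the chosen route, so it arrives with the nitrogen already protected and skips the desulfonylation and dehydrogenation steps.
- Against it here: A9 is a 1,2,3-trisubstituted pyrrole with two different alkenyl groups, and building it takes several regiocontrolled steps. Electrocyclization that interrupts pyrrole aromaticity needs high temperature, at which the skipped diene of A9 can undergo hydrogen shifts. The elimination of methanol needs acid or further heating, and the prenyl group is acid-sensitive.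
- Comparison: in positional control the two plans are equal. In the steps after ring formation the alternative is better, since A8 equals 16. In access to the precursor and in mildness of the ring-forming step (20 °C against well above 100 °C) the chosen plan is better, and it has close precedent on the same compound class.

Key step: step 6

Remark on the chemistry: 18 is taken as the commercial L,L-isomer; both of its stereocentres are erased in step 11, so any stereoisomer of 18 would serve equally.

## Route

Step 1
Reactants: 1 (trimethylsilyl)acetylene; 2 prenyl bromide (1-bromo-3-methylbut-2-ene)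
Product: 4 trimethyl(5-methylhex-4-en-1-yn-1-yl)silane, via silylethynylmagnesium bromide 3 (not isolated)
Conditions: EtMgBr, THF, 0 → 40 °C; then CuCl (5 mol%), 2, 40 °C
Reagents that add atoms: none
Why: Copper-catalysed allylic substitution of an alkynyl Grignard reagent; the alkynylcopper species should displace bromide at the unhindered primary carbon of 2 (SN2, not SN2′), and the silyl cap prevents double alkylation and keeps the product non-volatile.

Step 2
Reactants: 4 trimethyl(5-methylhex-4-en-1-yn-1-yl)silane
Product: 5 1-bromo-5-methylhex-4-en-1-yne
Conditions: NBS (1.1 equiv), AgNO3 (10 mol%), acetone, 20 °C, dark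
Reagents that add atoms: N-bromosuccinimide (NBS), O=C1CCC(=O)N1Br
Why: Silver-catalysed bromodesilylation of an alkynylsilane; AgNO3 turns the C–Si bond into a silver acetylide that NBS brominates much faster than it attacks the trisubstituted alkene in acetone in the dark.

Step 3
Reactants: 6 (triisopropylsilyl)acetylene; 7 1-tosylaziridine
Product: 9 4-methyl-N-[4-(triisopropylsilyl)but-3-yn-1-yl]benzenesulfonamide, via lithium silylacetylide 8 (not isolated)
Conditions: 6 (1.5 equiv), n-BuLi, THF, −78 °C; then 7, −78 → 20 °C; H2O
Reagents that add atoms: none
Why: Ring opening of an N-sulfonyl-activated aziridine by a lithium acetylide (SN2 at an unsubstituted ring carbon); excess acetylide should outcompete the product sulfonamide anion, and the bulky silyl group is a cap that survives the copper step.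

Step 4
Reactants: 9 4-methyl-N-[4-(triisopropylsilyl)but-3-yn-1-yl]benzenesulfonamide; 5 1-bromo-5-methylhex-4-en-1-yne
Product: 10 4-methyl-N-(5-methylhex-4-en-1-yn-1-yl)-N-[4-(triisopropylsilyl)but-3-yn-1-yl]benzenesulfonamide
Conditions: 5 (1.2 equiv), CuSO4·5H2O (10 mol%), 1,10-phenanthroline (20 mol%), K3PO4 (2 equiv), toluene, 70 °C
Reagents that add atoms: none
Why: Copper-catalysed N-alkynylation of a sulfonamide with a 1-bromoalkyne (Ullmann-type C(sp)–N coupling); the silyl cap blocks Cadiot–Chodkiewicz coupling of the tether alkyne with 5, and heterogeneous K3PO4 in toluene should be too weak to isomerize the skipped enyne.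

Step 5
Reactants: 10 4-methyl-N-(5-methylhex-4-en-1-yn-1-yl)-N-[4-(triisopropylsilyl)but-3-yn-1-yl]benzenesulfonamide
Product: 11 N-(but-3-yn-1-yl)-4-methyl-N-(5-methylhex-4-en-1-yn-1-yl)benzenesulfonamide
Conditions: TBAF (1.1 equiv), wet THF, 0 °C
Reagents that add atoms: none
Why: Fluoride-induced protodesilylation of an alkynylsilane; the ynamide and sulfonyl groups are inert to TBAF, and low temperature with short contact time should avoid base-induced ynamide-to-allenamide isomerization at the doubly activated CH2.

Step 6
Reactants: 11 N-(but-3-yn-1-yl)-4-methyl-N-(5-methylhex-4-en-1-yn-1-yl)benzenesulfonamide; 12 acetylene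
Product: 13 7-(3-methylbut-2-en-1-yl)-1-tosylindoline
Conditions: RhCl(PPh3)3 (5 mol%), acetylene (1 atm, saturated solution), toluene, 20 °C, slow addition of 11
Reagents that add atoms: none
Why: This is a rhodium-catalysed [2+2+2] alkyne cyclotrimerization, whose closest known case is the RhCl(PPh3)3-catalysed reaction of nitrogen-tethered ynamide diynes with acetylene to give 7-substituted N-sulfonylindolines. Loss of one PPh3 from RhCl(PPh3)3 frees two sites on monovalent rhodium, which bind both alkynes of 11; oxidative cyclization then joins the two inner alkyne carbons (C3a–C7a) and gives a bicyclic rhodacyclopentadiene of trivalent rhodium. This first event closes the five-membered nitrogen ring (N1, C2, C3, C3a, C7a) by metal-templated coupling across the three-atom N–CH2–CH2 tether. Acetylene then coordinates and inserts into a Rh–C bond, and reductive elimination forms C4–C5 and C6–C7, which closes the benzene ring and returns monovalent rhodium. No stereocentre is created. The selectivity needed is cross-reaction of 11 with acetylene over self-trimerization of either partner; the fast intramolecular oxidative coupling, a solution saturated with acetylene and slow addition of 11 should secure it. No regiochemical question arises, because acetylene is symmetrical and the ynamide fixes the prenyl-bearing carbon next to nitrogen. The trisubstituted prenyl alkene is a poor ligand for rhodium, and the sulfonyl group keeps the ynamide stable and the nitrogen non-coordinating.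

Step 7
Reactants: 13 7-(3-methylbut-2-en-1-yl)-1-tosylindoline
Product: 14 7-(3-methylbut-2-en-1-yl)indoline
Conditions: Mg turnings (10 equiv), MeOH, ultrasound, 20 °C
Reagents that add atoms: none
Why: Dissolving-metal desulfonylation by single-electron transfer from Mg to the N-aryl sulfonamide, which cleaves the N–S bond; Mg in MeOH does not reduce an isolated trisubstituted alkene.

Step 8
Reactants: 14 7-(3-methylbut-2-en-1-yl)indoline
Product: 15 7-(3-methylbut-2-en-1-yl)-1H-indole
Conditions: activated MnO2 (10 equiv), CH2Cl2, 20 °C
Reagents that add atoms: none
Why: Dehydrogenation of an indoline to the indole with activated MnO2, driven by aromatization; the reagent should leave the prenyl alkene and its allylic CH2 untouched.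

Step 9
Reactants: 15 7-(3-methylbut-2-en-1-yl)-1H-indole
Product: 17 3-bromo-7-(3-methylbut-2-en-1-yl)-1-{[2-(trimethylsilyl)ethoxy]methyl}-1H-indole, via N-SEM indole 16 (not isolated)
Conditions: NaH (1.05 equiv), DMF/THF, 0 °C; SEMCl (1.05 equiv), 0 → 20 °C; then NBS (1.0 equiv), −78 → 0 °C
Reagents that add atoms: 2-(trimethylsilyl)ethoxymethyl chloride (SEMCl), C[Si](C)(C)CCOCCl; N-bromosuccinimide (NBS), O=C1CCC(=O)N1Br
Why: N-alkylation of the sodium indolide followed in the same flask by electrophilic aromatic bromination at C3; C3 of an N-alkylindole is far more nucleophilic than the trisubstituted alkene, so one equivalent of NBS at −78 °C should brominate only the heterocycle.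

Step 10
Reactants: 18 (3S,6S)-3,6-dimethylpiperazine-2,5-dione, cyclo(L-Ala-L-Ala)
Product: 19 (2S,5S)-3,6-dimethoxy-2,5-dimethyl-2,5-dihydropyrazine
Conditions: Me3OBF4 (2.5 equiv), CH2Cl2, 20 °C; aq. K2CO3
Reagents that add atoms: trimethyloxonium tetrafluoroborate, C[O+](C)C.F[B-](F)(F)F
Why: O-alkylation of both lactam carbonyls with a trialkyloxonium salt (bis-lactim ether formation); the hard oxonium electrophile should alkylate at oxygen, and the two stereocentres are of no consequence because step 11 removes them.

Step 11
Reactants: 19 (2S,5S)-3,6-dimethoxy-2,5-dimethyl-2,5-dihydropyrazine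
Product: 20 2,5-dimethoxy-3,6-dimethylpyrazine
Conditions: DDQ (1.1 equiv), toluene, 20 → 60 °C
Reagents that add atoms: none
Why: Dehydrogenative aromatization of a dihydropyrazine with DDQ (hydride abstraction from a ring CH, then proton loss), driven by formation of the aromatic pyrazine.

Step 12
Reactants: 20 2,5-dimethoxy-3,6-dimethylpyrazine
Product: 21 2,5-dimethoxy-3,6-dimethylpyrazine 1-oxide
Conditions: mCPBA (1.05 equiv), CH2Cl2, 0 → 20 °C
Reagents that add atoms: 3-chloroperbenzoic acid (mCPBA), OOC(=O)c1cccc(Cl)c1
Why: Peracid N-oxidation of an azine; 20 is centrosymmetric, so both nitrogens are equivalent, and the first N-oxide deactivates the ring, so one equivalent of peracid should stop at the mono-N-oxide.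

Step 13
Reactants: 17 3-bromo-7-(3-methylbut-2-en-1-yl)-1-{[2-(trimethylsilyl)ethoxy]methyl}-1H-indole; 21 2,5-dimethoxy-3,6-dimethylpyrazine 1-oxide
Product: 22 2,5-dimethoxy-3-methyl-6-{[7-(3-methylbut-2-en-1-yl)-1-{[2-(trimethylsilyl)ethoxy]methyl}-1H-indol-3-yl]methyl}pyrazine 1-oxide
Conditions: 21 (2 equiv), Pd2(dba)3 (2.5 mol%), XPhos (10 mol%), NaOtBu (3 equiv), toluene, 110 °C
Reagents that add atoms: none
Why: Palladium-catalysed benzylic C(sp3)–H arylation of a 2-methylazine N-oxide with an aryl bromide; NaOtBu deprotonates the methyl group beside the N-oxide (the more acidic of the two), the carbanion transmetalates to the arylpalladium bromide formed from 17 and zerovalent palladium, and reductive elimination forms the C3–CH2 bond. Excess 21 should limit a second arylation.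

Step 14
Reactants: 22 2,5-dimethoxy-3-methyl-6-{[7-(3-methylbut-2-en-1-yl)-1-{[2-(trimethylsilyl)ethoxy]methyl}-1H-indol-3-yl]methyl}pyrazine 1-oxide
Product: 23 1-hydroxy-5-methoxy-3-methyl-6-{[7-(3-methylbut-2-en-1-yl)-1-{[2-(trimethylsilyl)ethoxy]methyl}-1H-indol-3-yl]methyl}pyrazin-2(1H)-one
Conditions: NaSEt (2 equiv), DMF, 60 °C; aq. NaH2PO4
Reagents that add atoms: none
Why: SN2 O-demethylation by a thiolate; the methoxy group on the carbon attached to the N-oxide nitrogen is the activated one because its leaving group is the resonance-stabilized cyclic hydroxamate, and once that anion has formed the ring should be too electron-rich for the second methyl ether to be cleaved.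

Step 15
Reactants: 23 1-hydroxy-5-methoxy-3-methyl-6-{[7-(3-methylbut-2-en-1-yl)-1-{[2-(trimethylsilyl)ethoxy]methyl}-1H-indol-3-yl]methyl}pyrazin-2(1H)-one
Product: 24 astepyrazinoxide, 1-hydroxy-5-methoxy-3-methyl-6-{[7-(3-methylbut-2-en-1-yl)-1H-indol-3-yl]methyl}pyrazin-2(1H)-one
Conditions: TBAF (5 equiv), ethylenediamine (5 equiv), THF, 65 °C; aq. NaH2PO4
Reagents that add atoms: none
Why: Fluoride-induced fragmentation of the N-SEM group (attack at silicon, loss of ethylene, collapse of the N-hydroxymethyl anion to formaldehyde, which ethylenediamine scavenges); the hydroxamic acid is present as its unreactive anion and the prenyl group is inert to basic fluoride.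

## Compound list

1 | (trimethylsilyl)acetylene | C#C[Si](C)(C)C | starting material
2 | prenyl bromide (1-bromo-3-methylbut-2-ene) | CC(C)=CCBr | starting material
3 | [(trimethylsilyl)ethynyl]magnesium bromide | C[Si](C)(C)C#C[Mg]Br | intermediate
4 | trimethyl(5-methylhex-4-en-1-yn-1-yl)silane | CC(C)=CCC#C[Si](C)(C)C | intermediate
5 | 1-bromo-5-methylhex-4-en-1-yne | CC(C)=CCC#CBr | intermediate
6 | (triisopropylsilyl)acetylene | C#C[Si](C(C)C)(C(C)C)C(C)C | starting material
7 | 1-tosylaziridine | Cc1ccc(cc1)S(=O)(=O)N1CC1 | starting material
8 | lithium (triisopropylsilyl)acetylide | [Li]C#C[Si](C(C)C)(C(C)C)C(C)C | intermediate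
9 | 4-methyl-N-[4-(triisopropylsilyl)but-3-yn-1-yl]benzenesulfonamide | Cc1ccc(cc1)S(=O)(=O)NCCC#C[Si](C(C)C)(C(C)C)C(C)C | intermediate
10 | 4-methyl-N-(5-methylhex-4-en-1-yn-1-yl)-N-[4-(triisopropylsilyl)but-3-yn-1-yl]benzenesulfonamide | CC(C)=CCC#CN(CCC#C[Si](C(C)C)(C(C)C)C(C)C)S(=O)(=O)c1ccc(C)cc1 | intermediate
11 | N-(but-3-yn-1-yl)-4-methyl-N-(5-methylhex-4-en-1-yn-1-yl)benzenesulfonamide | C#CCCN(C#CCC=C(C)C)S(=O)(=O)c1ccc(C)cc1 | intermediate
12 | acetylene | C#C | starting material
13 | 7-(3-methylbut-2-en-1-yl)-1-tosylindoline | CC(C)=CCc1cccc2c1N(S(=O)(=O)c1ccc(C)cc1)CC2 | intermediate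
14 | 7-(3-methylbut-2-en-1-yl)indoline | CC(C)=CCc1cccc2c1NCC2 | intermediate
15 | 7-(3-methylbut-2-en-1-yl)-1H-indole | CC(C)=CCc1cccc2cc[nH]c12 | intermediate
16 | 7-(3-methylbut-2-en-1-yl)-1-{[2-(trimethylsilyl)ethoxy]methyl}-1H-indole | C[Si](C)(C)CCOCn1ccc2cccc(CC=C(C)C)c21 | intermediate
17 | 3-bromo-7-(3-methylbut-2-en-1-yl)-1-{[2-(trimethylsilyl)ethoxy]methyl}-1H-indole | C[Si](C)(C)CCOCn1cc(Br)c2cccc(CC=C(C)C)c21 | intermediate
18 | (3S,6S)-3,6-dimethylpiperazine-2,5-dione, cyclo(L-Ala-L-Ala) | C[C@H]1C(=O)N[C@H](C(=O)N1)C | starting material
19 | (2S,5S)-3,6-dimethoxy-2,5-dimethyl-2,5-dihydropyrazine | C[C@H]1C(OC)=N[C@H](C(OC)=N1)C | intermediate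
20 | 2,5-dimethoxy-3,6-dimethylpyrazine | COc1nc(C)c(OC)nc1C | intermediate
21 | 2,5-dimethoxy-3,6-dimethylpyrazine 1-oxide | COc1nc(C)c(OC)[n+]([O-])c1C | intermediate
22 | 2,5-dimethoxy-3-methyl-6-{[7-(3-methylbut-2-en-1-yl)-1-{[2-(trimethylsilyl)ethoxy]methyl}-1H-indol-3-yl]methyl}pyrazine 1-oxide | COc1nc(C)c(OC)[n+]([O-])c1Cc1cn(COCC[Si](C)(C)C)c2c(CC=C(C)C)cccc12 | intermediate
23 | 1-hydroxy-5-methoxy-3-methyl-6-{[7-(3-methylbut-2-en-1-yl)-1-{[2-(trimethylsilyl)ethoxy]methyl}-1H-indol-3-yl]methyl}pyrazin-2(1H)-one | COc1nc(C)c(=O)n(O)c1Cc1cn(COCC[Si](C)(C)C)c2c(CC=C(C)C)cccc12 | intermediate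
24 | astepyrazinoxide, 1-hydroxy-5-methoxy-3-methyl-6-{[7-(3-methylbut-2-en-1-yl)-1H-indol-3-yl]methyl}pyrazin-2(1H)-one | COc1nc(C)c(=O)n(O)c1Cc1c[nH]c2c(CC=C(C)C)cccc12 | target

## Step count and least certain steps

Total: 15 steps. Longest linear sequence: 11 steps (steps 1, 2, 4, 5, 6, 7, 8, 9, 13, 14, 15). Step 3 and steps 10–12 are side branches.

**Step 6 (key step).** The diyne may react with itself: the terminal alkyne of a second molecule of 11 can insert into the rhodacycle in place of acetylene, or the terminal alkyne can dimerize at rhodium. Both become serious if the solution is not kept saturated with gas. Fallback from 11, returning at 13: the gas is replaced by vinyl acetate (CC(=O)OC=C) as a liquid acetylene equivalent under [Rh(cod)2]BF4/BINAP catalysis in CH2Cl2. Cyclotrimerization with the alkene should give racemic 7-(3-methylbut-2-en-1-yl)-1-tosyl-2,3,5,6-tetrahydro-1H-indol-5-yl acetate F1, whose acetate position is immaterial. F1 should lose acetic acid on gentle warming and aromatize to 13.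

**Step 13.** Three processes may compete at 110 °C under alkoxide: thermal transfer of the methyl group from the methoxy oxygen to the N-oxide oxygen, a second arylation at the more acidic diarylmethane CH2 of the product, and base- or palladium hydride-induced migration of the prenyl double bond into conjugation. Fallback from 21 and 17, returning at 22: 21 is metalated at the activated methyl group with TMPZnCl·LiCl in THF at 25 °C to give [(3,6-dimethoxy-5-methyl-1-oxidopyrazin-2-yl)methyl]zinc chloride F2. F2 is then joined to 17 by Negishi coupling with Pd(OAc)2/SPhos at 25–50 °C, which replaces the hot alkoxide conditions with a preformed benzylic zinc reagent.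

**Step 14.** The thiolate may fail to discriminate sufficiently between the two methyl ethers, or may add to the ring carbon instead of attacking the methyl group. Fallback from 22, returning at 23: the mechanism is changed from substitution at the methyl carbon to addition–elimination at the ring carbon with aqueous NaOH in dioxane at 80 °C. Regiocontrol then comes from the N-oxide, which activates only the carbon attached to it towards a Meisenheimer-type adduct. No new compound is involved.

**Step 15.** Cleavage of the N-SEM group, hindered by the C7 substituent, may be incomplete or may stall at the N-hydroxymethyl stage, and prolonged heating may erode the N–O function. Fallback from 15 (with 21), returning at 24: the protecting group is changed to a carbamate.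
- 15 is brominated with NBS in THF at −78 °C to 3-bromo-7-(3-methylbut-2-en-1-yl)-1H-indole F3.
- F3 is acylated in the same flask with Boc2O and DMAP to tert-butyl 3-bromo-7-(3-methylbut-2-en-1-yl)-1H-indole-1-carboxylate F4.
- Negishi coupling of F4 with the zinc reagent F2 (Pd(OAc)2/SPhos, THF, 40 °C) gives tert-butyl 3-[(3,6-dimethoxy-5-methyl-1-oxidopyrazin-2-yl)methyl]-7-(3-methylbut-2-en-1-yl)-1H-indole-1-carboxylate F5.
- NaOMe in MeOH at 20 °C removes the carbamate to give 2,5-dimethoxy-3-methyl-6-{[7-(3-methylbut-2-en-1-yl)-1H-indol-3-yl]methyl}pyrazine 1-oxide F6.
- F6 is demethylated with NaSEt in DMF as in step 14 to give 24.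

**Step 4.** The bromoalkyne may be lost to copper-mediated homocoupling, or the skipped enyne may isomerize under base before the C–N bond forms. Fallback from 9 and 2, returning at 10: 9 is added to trichloroethylene (Cs2CO3, DMF, 50 °C) to give (E)-N-(1,2-dichlorovinyl)-4-methyl-N-[4-(triisopropylsilyl)but-3-yn-1-yl]benzenesulfonamide F7. PhLi (2.2 equiv, THF, −78 °C) converts F7 by elimination and chlorine–lithium exchange into the lithium ynamide acetylide F8. F8 is alkylated with 2 in the presence of CuCl, as in step 1, to give 10 without the use of 5.

## Further compounds

F1 | step 6 | racemic 7-(3-methylbut-2-en-1-yl)-1-tosyl-2,3,5,6-tetrahydro-1H-indol-5-yl acetate | CC(=O)OC1CC(CC=C(C)C)=C2N(S(=O)(=O)c3ccc(C)cc3)CCC2=C1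
F2 | step 13 | [(3,6-dimethoxy-5-methyl-1-oxidopyrazin-2-yl)methyl]zinc chloride | COc1nc(C)c(OC)[n+]([O-])c1C[Zn]Cl
F0 | step 14 | none | none
F3 | step 15 | 3-bromo-7-(3-methylbut-2-en-1-yl)-1H-indole | CC(C)=CCc1cccc2c(Br)c[nH]c12
F4 | step 15 | tert-butyl 3-bromo-7-(3-methylbut-2-en-1-yl)-1H-indole-1-carboxylate | CC(C)=CCc1cccc2c(Br)cn(C(=O)OC(C)(C)C)c12
F5 | step 15 | tert-butyl 3-[(3,6-dimethoxy-5-methyl-1-oxidopyrazin-2-yl)methyl]-7-(3-methylbut-2-en-1-yl)-1H-indole-1-carboxylate | COc1nc(C)c(OC)[n+]([O-])c1Cc1cn(C(=O)OC(C)(C)C)c2c(CC=C(C)C)cccc12
F6 | step 15 | 2,5-dimethoxy-3-methyl-6-{[7-(3-methylbut-2-en-1-yl)-1H-indol-3-yl]methyl}pyrazine 1-oxide | COc1nc(C)c(OC)[n+]([O-])c1Cc1c[nH]c2c(CC=C(C)C)cccc12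
F7 | step 4 | (E)-N-(1,2-dichlorovinyl)-4-methyl-N-[4-(triisopropylsilyl)but-3-yn-1-yl]benzenesulfonamide | Cl/C=C(/Cl)N(CCC#C[Si](C(C)C)(C(C)C)C(C)C)S(=O)(=O)c1ccc(C)cc1
F8 | step 4 | lithium {N-tosyl-N-[4-(triisopropylsilyl)but-3-yn-1-yl]amino}acetylide | [Li]C#CN(CCC#C[Si](C(C)C)(C(C)C)C(C)C)S(=O)(=O)c1ccc(C)cc1
A1 | alternative 1 | racemic N-allyloxy-N-pyruvoyl-7-prenyltryptophan 6-bromopyridin-2-ylamide | CC(=O)C(=O)N(OCC=C)C(Cc1c[nH]c2c(CC=C(C)C)cccc12)C(=O)Nc1cccc(Br)n1
A2 | alternative 1 | 2-[7-(3-methylbut-2-en-1-yl)-1H-indol-3-yl]acetaldehyde O-allyl oxime | C=CCON=CCc1c[nH]c2c(CC=C(C)C)cccc12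
A3 | alternative 1 | pyruvic acid | CC(=O)C(=O)O
A4 | alternative 1 | 2-bromo-6-isocyanopyridine | [C-]#[N+]c1cccc(Br)n1
A5 | alternative 2 | 2,5-dimethoxy-3-methyl-6-{[7-(3-methylbut-2-en-1-yl)-2-(trimethylsilyl)-1H-indol-3-yl]methyl}pyrazine 1-oxide | COc1nc(C)c(OC)[n+]([O-])c1Cc1c([Si](C)(C)C)[nH]c2c(CC=C(C)C)cccc12
A6 | alternative 2 | 2-bromo-6-(3-methylbut-2-en-1-yl)aniline | Nc1c(Br)cccc1CC=C(C)C
A7 | alternative 2 | 2,5-dimethoxy-3-methyl-6-[3-(trimethylsilyl)prop-2-yn-1-yl]pyrazine 1-oxide | COc1nc(C)c(OC)[n+]([O-])c1CC#C[Si](C)(C)C
A8 | alternative 3 | 7-(3-methylbut-2-en-1-yl)-1-{[2-(trimethylsilyl)ethoxy]methyl}-1H-indole | C[Si](C)(C)CCOCn1ccc2cccc(CC=C(C)C)c21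
A9 | alternative 3 | 3-[(E)-2-methoxyethenyl]-2-(5-methylhexa-1,4-dien-2-yl)-1-{[2-(trimethylsilyl)ethoxy]methyl}-1H-pyrrole | CO/C=C/c1ccn(COCC[Si](C)(C)C)c1C(=C)CC=C(C)C
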